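**Plan**
1. Retrosynthetic cuts: first the two O–Si bonds at O7 and O7''. Then C4–C4a, C4''–C4a'', O1–C8a and O1''–C8a'' are cut together, which removes each ring A as a 2-fluoroaryl anion.
2. Enabling feature: C4–C3–C3''–C4'' is a 2,3-disubstituted succinyl unit, and C2 and C2'' carry oxygen. The two rings C without rings A are therefore a crossed dilactone, a 4,8-diaryl-3,7-dioxabicyclo[3.3.0]octane-2,6-dione (O on C2 acylated by C4'', O on C2'' by C4).
3. The dilactone is cut at both benzylic C–O bonds to (2R,3R)-2,3-bis(4-methoxybenzyl)succinic acid, and this acid at C3–C3'' to two 3-(4-methoxyphenyl)propanoyl units.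
4. Forward order: C3–C3'' by oxidative enolate dimerisation, both lactone rings by twofold benzylic oxidation, both pyranone rings together in the key step, then desilylation.
5. Stereochemistry: the (S)-oxazolidinone sets the two succinate centres. These allow only a cis-fused bicycle with both aryl groups exo, which fixes 2S and 2''S. C3 and C3'' are then re-set to trans (3R, 3''R) by equilibration against the untouched C2 centres.

Key step: step 6

Assumption: flavonoid numbering is used (second half doubly primed), and among the C3/C3'' epimers with fixed 2S,2''S centres the trans,trans isomer is taken as the most stable, as in simple 3-substituted flavanones.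

Step 1
Reactants: 1 3-(4-methoxyphenyl)propanoyl chloride; 2 (4S)-4-isopropyl-1,3-oxazolidin-2-one
Product: 3 (4S)-4-isopropyl-3-[3-(4-methoxyphenyl)propanoyl]-1,3-oxazolidin-2-one
Conditions: Et3N, DMAP (cat.), CH2Cl2, 0 °C → rt
Reagents that add atoms: none
Why: DMAP-catalysed N-acylation of an oxazolidinone with an acid chloride is routine and leaves the C4 centre of the auxiliary untouched.

Step 2
Reactants: 3 (4S)-4-isopropyl-3-[3-(4-methoxyphenyl)propanoyl]-1,3-oxazolidin-2-one (two equivalents)
Product: 6 (2R,3R)-2,3-bis(4-methoxybenzyl)-1,4-bis[(4S)-4-isopropyl-2-oxo-1,3-oxazolidin-3-yl]butane-1,4-dione, via lithium Z-enolate 4 (not isolated), via trichlorotitanium Z-enolate 5 (not isolated)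
Conditions: LDA, THF, −78 °C; TiCl4, −78 → 0 °C
Reagents that add atoms: none
Why: Oxidative enolate homocoupling, known for N-(3-arylpropanoyl)oxazolidinones: the chelated Z-enolate 5 hands one electron to tetravalent titanium and the α-carbonyl radicals join C3 to C3'' through the faces turned away from the isopropyl groups, so both new centres should be R and the minor R,S dimer is removed by crystallisation or chromatography.

Step 3
Reactants: 6 (2R,3R)-2,3-bis(4-methoxybenzyl)-1,4-bis[(4S)-4-isopropyl-2-oxo-1,3-oxazolidin-3-yl]butane-1,4-dione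
Product: 7 (2R,3R)-2,3-bis(4-methoxybenzyl)butanedioic acid
Conditions: LiOH, H2O2, THF/H2O, 0 °C → rt; Na2SO3; HCl to pH 2
Reagents that add atoms: hydrogen peroxide (acting as LiOOH), OO
Why: Hydroperoxide cleavage of N-acyloxazolidinones: the small α-effect nucleophile LiOOH attacks the exocyclic carbonyl even of hindered imides and is too weakly basic to epimerise the α-centres, and the auxiliary is recovered.

Step 4
Reactants: 7 (2R,3R)-2,3-bis(4-methoxybenzyl)butanedioic acid
Product: 8 (1S,4S,5S,8S)-4,8-bis(4-methoxyphenyl)-3,7-dioxabicyclo[3.3.0]octane-2,6-dione (cis-fused, both aryl groups exo)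
Conditions: DDQ (2.5 equiv), AcOH, 80 °C
Reagents that add atoms: none
Why: DDQ benzylic C–H oxidation with carboxylic acid capture, the oxidative lactonisation known for 4-(4-methoxyphenyl)butanoic acids: hydride loss gives a 4-methoxybenzylic cation that only the γ-carboxyl of the other half can reach (5-exo-trig; the nearer carboxyl would give a β-lactone), the R,R backbone allows only the cis-fused bicycle, and each aryl group settles on the convex exo face trans to the neighbouring acyl carbon, which sets both benzylic centres S, with reversible ionisation in AcOH correcting any endo isomer.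

Step 5
Reactants: 9 3-fluoro-5-methoxyphenol
Product: 10 (3-fluoro-5-methoxyphenoxy)triisopropylsilane
Conditions: TIPSCl, imidazole, DMF, rt
Reagents that add atoms: chlorotriisopropylsilane (TIPSCl), CC(C)[Si](Cl)(C(C)C)C(C)C
Why: Standard silylation of a phenol; the triisopropylsilyl ether is chosen because it neither directs lithiation nor leaves room for it at its two ortho positions, and it resists lithium alkoxides.

Step 6
Reactants: 8 (1S,4S,5S,8S)-4,8-bis(4-methoxyphenyl)-3,7-dioxabicyclo[3.3.0]octane-2,6-dione; 10 (3-fluoro-5-methoxyphenoxy)triisopropylsilane (two equivalents)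
Product: 15 (2S,3R,2''S,3''R)-5,5''-dimethoxy-2,2''-bis(4-methoxyphenyl)-7,7''-bis(triisopropylsilyloxy)-3,3''-bichroman-4,4''-dione, via aryllithium 11 (not isolated), via dilithium bis-lactolate 12 (not isolated), via dilithium diketo dialkoxide 13 (not isolated), via cis-cis biflavanone 14 (not isolated)
Conditions: 10 (2.4 equiv), s-BuLi (2.3 equiv), THF, −78 °C; 8 in THF, −78 °C; t-BuOH (1 equiv), DMPU, −78 → 23 °C; aq NH4Cl
Reagents that add atoms: none
Why: Proposed new method: directed ortho-metalation of 10 at the carbon between fluorine and methoxy (the bulky silyloxy group screens its own neighbours) gives 11, which below −70 °C adds once to each lactone carbonyl of 8 (C4–C4a and C4''–C4a'') and rests as bis-lactolate 12; on warming 12 collapses to 13, where each lactone has released its benzylic alkoxide onto the carbon β to the ketone born from the other lactone. Each alkoxide then attacks the fluorine-bearing carbon of the aroyl group on its own C3 by addition–elimination (SNAr) and LiF is lost, forming O1–C8a and O1''–C8a''; both pyranone rings close in the same mode, a six-membered attack that counts as 6-endo-trig on the vinylogous acyl fluoride C8a=C4a–C4=O. The closest known reactions are the opening of γ-lactones by aryllithiums to γ-hydroxy ketones and the base-induced cyclisation of β-hydroxy 2-fluoroaryl ketones to chroman-4-ones; new is their twofold relay in one flask on a crossed dilactone. C2 and C2'' stay S because no bond to them is broken, whereas C3 and C3'' first appear cis (14) and are brought to the trans, diequatorial 3R,3''R arrangement by LiOt-Bu/t-BuOH proton exchange through the enolate, controlled thermodynamically by the adjacent C2 aryl groups. Needed are one addition per carbonyl (secured by the two ortho substituents of 11 and the persistent lactolate), addition rather than bridgehead deprotonation (the stabilised aryl anion is a modest base, and an enolate of 8 could expel carboxylate only by a retro-5-endo-trig path, so it returns 8 unchanged on protonation because only the cis-fused bicycle is viable), and six- over seven-membered closure with fluoride, not methoxide, as leaving group (own versus remote aroyl ring). SNAr must also outrun retro-aldol cleavage of C2–C3 and E1cB opening at O1–C2, for which lithium chelation of the aldolate, the proton shuttle and a ceiling of ambient temperature are relied on.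

Step 7
Reactants: 15 (2S,3R,2''S,3''R)-5,5''-dimethoxy-2,2''-bis(4-methoxyphenyl)-7,7''-bis(triisopropylsilyloxy)-3,3''-bichroman-4,4''-dione
Product: 16 4',4''',5,5''-tetramethylchamaejasmin, (2S,3R,2''S,3''R)-7,7''-dihydroxy-5,5''-dimethoxy-2,2''-bis(4-methoxyphenyl)-3,3''-bichroman-4,4''-dione
Conditions: TBAF, AcOH, THF, 0 °C; then HCl, MeOH, 40 °C
Reagents that add atoms: none
Why: Fluoride-induced cleavage of aryl silyl ethers, buffered so that no phenoxide or enolate builds up, followed by acid-catalysed keto–enol equilibration that should carry any residual cis C3 or C3'' centre to the trans isomer while C2 and C2'' are not touched.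

**Compound list**
1 | 3-(4-methoxyphenyl)propanoyl chloride | COc1ccc(CCC(=O)Cl)cc1 | starting material
2 | (4S)-4-isopropyl-1,3-oxazolidin-2-one | CC(C)[C@H]1COC(=O)N1 | starting material
3 | (4S)-4-isopropyl-3-[3-(4-methoxyphenyl)propanoyl]-1,3-oxazolidin-2-one | COc1ccc(CCC(=O)N2[C@@H](C(C)C)COC2=O)cc1 | intermediate
4 | lithium (Z)-enolate of 3 | COc1ccc(C/C=C(\O[Li])N2[C@@H](C(C)C)COC2=O)cc1 | intermediate
5 | trichlorotitanium (Z)-enolate of 3 | COc1ccc(C/C=C(\O[Ti](Cl)(Cl)Cl)N2[C@@H](C(C)C)COC2=O)cc1 | intermediate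
6 | (2R,3R)-2,3-bis(4-methoxybenzyl)-1,4-bis[(4S)-4-isopropyl-2-oxo-1,3-oxazolidin-3-yl]butane-1,4-dione | O=C1OC[C@H](C(C)C)N1C(=O)[C@H](Cc1ccc(OC)cc1)[C@@H](Cc1ccc(OC)cc1)C(=O)N1[C@@H](C(C)C)COC1=O | intermediate
7 | (2R,3R)-2,3-bis(4-methoxybenzyl)butanedioic acid | OC(=O)[C@H](Cc1ccc(OC)cc1)[C@@H](Cc1ccc(OC)cc1)C(=O)O | intermediate
8 | (1S,4S,5S,8S)-4,8-bis(4-methoxyphenyl)-3,7-dioxabicyclo[3.3.0]octane-2,6-dione, exo,exo | COc1ccc(cc1)[C@H]2OC(=O)[C@H]3[C@@H]2C(=O)O[C@@H]3c1ccc(OC)cc1 | intermediate
9 | 3-fluoro-5-methoxyphenol | COc1cc(O)cc(F)c1 | starting material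
10 | (3-fluoro-5-methoxyphenoxy)triisopropylsilane | COc1cc(F)cc(O[Si](C(C)C)(C(C)C)C(C)C)c1 | intermediate
11 | 2-fluoro-6-methoxy-4-(triisopropylsilyloxy)phenyllithium | [Li]c1c(F)cc(O[Si](C(C)C)(C(C)C)C(C)C)cc1OC | intermediate
12 | dilithium salt of (1S,4S,5S,8S)-2,6-bis[2-fluoro-6-methoxy-4-(triisopropylsilyloxy)phenyl]-4,8-bis(4-methoxyphenyl)-3,7-dioxabicyclo[3.3.0]octane-2,6-diol (hemiketal carbons undefined) | COc1ccc(cc1)[C@H]2OC(O[Li])(c4c(F)cc(O[Si](C(C)C)(C(C)C)C(C)C)cc4OC)[C@H]3[C@@H]2C(O[Li])(c4c(F)cc(O[Si](C(C)C)(C(C)C)C(C)C)cc4OC)O[C@@H]3c1ccc(OC)cc1 | intermediate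
13 | dilithium (1S,2S,3S,4S)-2,3-bis[2-fluoro-6-methoxy-4-(triisopropylsilyloxy)benzoyl]-1,4-bis(4-methoxyphenyl)butane-1,4-diolate | COc1ccc(cc1)[C@@H](O[Li])[C@@H](C(=O)c1c(F)cc(O[Si](C(C)C)(C(C)C)C(C)C)cc1OC)[C@H](C(=O)c1c(F)cc(O[Si](C(C)C)(C(C)C)C(C)C)cc1OC)[C@H](O[Li])c1ccc(OC)cc1 | intermediate
14 | (2S,3S,2''S,3''S)-5,5''-dimethoxy-2,2''-bis(4-methoxyphenyl)-7,7''-bis(triisopropylsilyloxy)-3,3''-bichroman-4,4''-dione (cis,cis) | COc1ccc([C@H]2Oc3cc(O[Si](C(C)C)(C(C)C)C(C)C)cc(OC)c3C(=O)[C@H]2[C@@H]2C(=O)c3c(OC)cc(O[Si](C(C)C)(C(C)C)C(C)C)cc3O[C@@H]2c2ccc(OC)cc2)cc1 | intermediate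
15 | (2S,3R,2''S,3''R)-5,5''-dimethoxy-2,2''-bis(4-methoxyphenyl)-7,7''-bis(triisopropylsilyloxy)-3,3''-bichroman-4,4''-dione (trans,trans) | COc1ccc([C@H]2Oc3cc(O[Si](C(C)C)(C(C)C)C(C)C)cc(OC)c3C(=O)[C@@H]2[C@H]2C(=O)c3c(OC)cc(O[Si](C(C)C)(C(C)C)C(C)C)cc3O[C@@H]2c2ccc(OC)cc2)cc1 | intermediate
16 | 4',4''',5,5''-tetramethylchamaejasmin | COc1ccc([C@H]2Oc3cc(O)cc(OC)c3C(=O)[C@@H]2[C@H]2C(=O)c3c(OC)cc(O)cc3O[C@@H]2c2ccc(OC)cc2)cc1 | target

**Step count**
- Total steps: 7.
- Longest linear sequence: 6 (steps 1, 2, 3, 4, 6, 7).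

**Steps most likely to fail**

**Step 6.**
- Several processes could defeat the relay:
  - The aryllithium may be spent on bridgehead deprotonation.
  - It may lose LiF to an aryne on local warming.
  - The lithium aldolate may fragment by retro-aldol before fluoride is displaced.
  - Silicon may migrate from the phenol oxygen to an alkoxide and switch off the SNAr.
  - Prolonged base contact may open O1–C2 and erode C2.
- The fallback sets out from 8, returns at 15, and separates the events with known reactions.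
- 8 is opened with MeNHOMe·HCl and AlMe3 in CH2Cl2 to the bis(N-methoxy-N-methylamide) diol F1.
- F1 is silylated at once (TESOTf, 2,6-lutidine) to the bis(triethylsilyl) ether F2.
- F2 is treated with 11 at −78 °C (Weinreb ketone synthesis) to give the bis(aryl ketone) F3.
- PPTS in MeOH then frees the diol diketone F4 without touching the aryl silyl ethers.
- NaH in THF closes both pyranone rings by the established cyclisation of β-hydroxy 2-fluoroaryl ketones.
- A catalytic amount of DBU finishes the C3/C3'' equilibration to 15.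

**Step 4.**
- Hydride abstraction may be sluggish because each benzylic carbon sits next to the electron-poor succinate.
- The cation may lose the C3 proton to a benzylidene succinate, which erases a backbone centre.
- The fallback sets out from 7, returns at 8, and replaces hydride abstraction by radical halogenation.
- 7 is esterified (MeI, K2CO3, DMF) to the dimethyl succinate F5.
- Wohl–Ziegler bromination (NBS, AIBN, PhCF3, 80 °C) gives the bis(benzylic bromide) F6.
- On continued heating F6 ionises and is captured by the γ-ester carbonyl with loss of bromomethane.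
- The same convex-face preference should deliver exo,exo 8.

**Step 2.**
- Facial selectivity in the radical recombination may be only moderate.
- Part of the enolate may return to 3 by protonation or be chlorinated.
- The fallback sets out from 3, returns at 7, and forms C3–C3'' by a stereospecific SN2 reaction in place of an oxidation.
- O-methyl-D-tyrosine is diazotised with retention (NaNO2, aq H2SO4) to (R)-2-hydroxy-3-(4-methoxyphenyl)propanoic acid F7.
- F7 is benzylated (BnBr, Cs2CO3) to the benzyl ester F8.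
- F8 is converted with Tf2O and 2,6-lutidine into the (R)-triflate F9.
- Enolate 4, made from 3 with LDA, displaces the triflate with inversion under auxiliary control to give the imide benzyl ester F10.
- Hydrogenolysis (H2, Pd/C) gives the imide acid F11.
- LiOH/H2O2 then releases 7.

**Further compounds**
F1 | step 6 | (2S,3S)-2,3-bis[(S)-hydroxy(4-methoxyphenyl)methyl]-N1,N4-dimethoxy-N1,N4-dimethylbutanediamide | COc1ccc(cc1)[C@@H](O)[C@@H](C(=O)N(C)OC)[C@H](C(=O)N(C)OC)[C@H](O)c1ccc(OC)cc1
F2 | step 6 | (2S,3S)-N1,N4-dimethoxy-2,3-bis[(S)-(4-methoxyphenyl)(triethylsilyloxy)methyl]-N1,N4-dimethylbutanediamide | COc1ccc(cc1)[C@@H](O[Si](CC)(CC)CC)[C@@H](C(=O)N(C)OC)[C@H](C(=O)N(C)OC)[C@H](O[Si](CC)(CC)CC)c1ccc(OC)cc1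
F3 | step 6 | (2S,3S)-1,4-bis[2-fluoro-6-methoxy-4-(triisopropylsilyloxy)phenyl]-2,3-bis[(S)-(4-methoxyphenyl)(triethylsilyloxy)methyl]butane-1,4-dione | COc1ccc(cc1)[C@@H](O[Si](CC)(CC)CC)[C@@H](C(=O)c1c(F)cc(O[Si](C(C)C)(C(C)C)C(C)C)cc1OC)[C@H](C(=O)c1c(F)cc(O[Si](C(C)C)(C(C)C)C(C)C)cc1OC)[C@H](O[Si](CC)(CC)CC)c1ccc(OC)cc1
F4 | step 6 | (2S,3S)-1,4-bis[2-fluoro-6-methoxy-4-(triisopropylsilyloxy)phenyl]-2,3-bis[(S)-hydroxy(4-methoxyphenyl)methyl]butane-1,4-dione | COc1ccc(cc1)[C@@H](O)[C@@H](C(=O)c1c(F)cc(O[Si](C(C)C)(C(C)C)C(C)C)cc1OC)[C@H](C(=O)c1c(F)cc(O[Si](C(C)C)(C(C)C)C(C)C)cc1OC)[C@H](O)c1ccc(OC)cc1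
F5 | step 4 | dimethyl (2R,3R)-2,3-bis(4-methoxybenzyl)butanedioate | COC(=O)[C@H](Cc1ccc(OC)cc1)[C@@H](Cc1ccc(OC)cc1)C(=O)OC
F6 | step 4 | dimethyl 2,3-bis[bromo(4-methoxyphenyl)methyl]butanedioate, backbone as in 7, bromide epimers | COC(=O)[C@H](C(Br)c1ccc(OC)cc1)[C@@H](C(Br)c1ccc(OC)cc1)C(=O)OC
F7 | step 2 | (R)-2-hydroxy-3-(4-methoxyphenyl)propanoic acid | COc1ccc(C[C@@H](O)C(=O)O)cc1
F8 | step 2 | benzyl (R)-2-hydroxy-3-(4-methoxyphenyl)propanoate | COc1ccc(C[C@@H](O)C(=O)OCc2ccccc2)cc1
F9 | step 2 | benzyl (R)-3-(4-methoxyphenyl)-2-(trifluoromethylsulfonyloxy)propanoate | COc1ccc(C[C@@H](OS(=O)(=O)C(F)(F)F)C(=O)OCc2ccccc2)cc1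
F10 | step 2 | benzyl (2R,3R)-2,3-bis(4-methoxybenzyl)-4-[(4S)-4-isopropyl-2-oxo-1,3-oxazolidin-3-yl]-4-oxobutanoate | O=C1OC[C@H](C(C)C)N1C(=O)[C@H](Cc1ccc(OC)cc1)[C@@H](Cc1ccc(OC)cc1)C(=O)OCc1ccccc1
F11 | step 2 | (2R,3R)-2,3-bis(4-methoxybenzyl)-4-[(4S)-4-isopropyl-2-oxo-1,3-oxazolidin-3-yl]-4-oxobutanoic acid | O=C1OC[C@H](C(C)C)N1C(=O)[C@H](Cc1ccc(OC)cc1)[C@@H](Cc1ccc(OC)cc1)C(=O)O
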